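**Retrosynthetic overview**
- Burmanin C comes from removal of one TIPS and one MOM group from a protected biaryl; the aryl–quinone bond is made by Suzuki–Miyaura coupling of 2-bromo-5-methoxy-7-methyl-1,4-naphthoquinone with a 2-naphthyl pinacol boronate.
- The bromoquinone comes from O-methylation of 2-bromo-7-methyljuglone, itself from a bromine-directed Diels–Alder reaction of 2,5-dibromo-1,4-benzoquinone with a senecioate-derived silyl ketene acetal diene.
- The boronate comes from OMOM-directed ortho-lithiation/borylation; its 1-OH/4-OMe pattern comes from para-oxidation of a 1-naphthol to the quinone monoketal and reductive aromatisation.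
- The 1-naphthol comes from anionic cyclisation of an ortho-methallyl benzamide, made by directed ortho-metalation of a benzamide derived from 3-hydroxy-2-methoxybenzoic acid.
- Ring order: the benzo ring of the quinone half is built onto the quinone ring; the second ring of the naphthol half is built onto the benzamide ring; the two bicycles are joined last.

Assumption: the target SMILES has no stereocentre and no descriptor for the biaryl axis, so the compound is made as drawn and no stereocontrol is needed.

**Route**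

Step 1
Reactants: 1 methyl 3-methylbut-2-enoate
Product: 3 silyl ketene acetal diene 1-methoxy-3-methyl-1-(trimethylsilyloxy)buta-1,3-diene, via lithium dienolate 2 (not isolated)
Conditions: LiN(iPr)2, THF, −78 °C; Me3SiCl, −78 °C → rt; distil
Reagents that add atoms: chlorotrimethylsilane, C[Si](C)(C)Cl
Why: Kinetic γ-deprotonation of the senecioate gives the extended dienolate, which is trapped on oxygen (silyl ketene acetal formation) to give the 1,1-dioxygenated diene.

Step 2
Reactants: 3 silyl ketene acetal diene; 4 2,5-dibromo-1,4-benzoquinone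
Product: 6 2-bromo-5-hydroxy-7-methylnaphthalene-1,4-dione, via Diels–Alder adduct 5 (not isolated)
Conditions: PhH, rt; then SiO2, CH2Cl2, rt
Reagents that add atoms: none
Why: In this regioselective Diels–Alder reaction the nucleophilic CH2 terminus of the diene bonds to the unbrominated carbon of a C(Br)=CH unit, so loss of HBr and MeOSiMe3 (aromatisation) leaves the new OH peri to the carbonyl remote from the surviving bromine.

Step 3
Reactants: 6 2-bromo-5-hydroxy-7-methylnaphthalene-1,4-dione
Product: 7 2-bromo-5-methoxy-7-methylnaphthalene-1,4-dione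
Conditions: MeI, Ag2O, CHCl3, rt, dark
Reagents that add atoms: iodomethane, CI
Why: Neutral Ag2O-promoted O-methylation of the chelated peri-phenol (Purdie-type) avoids basic nucleophiles that would attack the bromoquinone.

Step 4
Reactants: 8 3-hydroxy-2-methoxybenzoic acid
Product: 9 N,N-diethyl-3-hydroxy-2-methoxybenzamide
Conditions: Et2NH (3 equiv), iPrN=C=NiPr, HOBt (cat.), CH2Cl2, 0 °C → rt
Reagents that add atoms: diethylamine, CCNCC
Why: Carbodiimide amide coupling installs the tertiary amide used later as directing group; excess amine cleaves any aryl ester formed at the free phenol.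

Step 5
Reactants: 9 N,N-diethyl-3-hydroxy-2-methoxybenzamide
Product: 10 N,N-diethyl-2-methoxy-3-(triisopropylsilyloxy)benzamide
Conditions: iPr3SiCl, imidazole, DMF, rt
Reagents that add atoms: chlorotriisopropylsilane, CC(C)[Si](Cl)(C(C)C)C(C)C
Why: Silyl ether formation masks the phenol with a bulky group that tolerates organolithiums and does not direct lithiation.

Step 6
Reactants: 10 N,N-diethyl-2-methoxy-3-(triisopropylsilyloxy)benzamide; 11 3-bromo-2-methylprop-1-ene
Product: 14 N,N-diethyl-2-methoxy-6-(2-methylprop-2-enyl)-3-(triisopropylsilyloxy)benzamide, via aryllithium 12 (not isolated), via arylmagnesium bromide 13 (not isolated)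
Conditions: s-BuLi, TMEDA, THF, −78 °C; MgBr2·OEt2, −78 → 0 °C; then 11, 0 °C → rt
Reagents that add atoms: none
Why: Directed ortho-metalation by the diethylamide occurs at its only free ortho position, and transmetalation to magnesium allows clean allylation by methallyl bromide.

Step 7
Reactants: 14 N,N-diethyl-2-methoxy-6-(2-methylprop-2-enyl)-3-(triisopropylsilyloxy)benzamide
Product: 16 8-methoxy-3-methyl-7-(triisopropylsilyloxy)naphthalen-1-ol, via allyllithium 15 (not isolated)
Conditions: LiN(iPr)2 (2.5 equiv), THF, −78 °C → rt; 1 M HCl work-up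
Reagents that add atoms: none
Why: In this anionic ring annulation of an ortho-allyl benzamide, the benzylic–allylic anion attacks the amide carbonyl through its terminal carbon, diethylamide is lost and the ketone tautomerises to the 3-methyl-1-naphthol.

Step 8
Reactants: 16 8-methoxy-3-methyl-7-(triisopropylsilyloxy)naphthalen-1-ol
Product: 18 4,8-dimethoxy-3-methyl-7-(triisopropylsilyloxy)naphthalen-1-ol, via quinone monoketal 17 (not isolated)
Conditions: PhI(OAc)2 (2.2 equiv), MeOH, 0 °C; then Zn dust, AcOH, rt
Reagents that add atoms: methanol, CO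
Why: Hypervalent-iodine oxidative dearomatisation delivers methanol para to the free OH to give the quinone monoketal, and reductive aromatisation by zinc expels one methoxide, leaving the 4-methoxy-1-naphthol with the two oxygens differentiated.

Step 9
Reactants: 18 4,8-dimethoxy-3-methyl-7-(triisopropylsilyloxy)naphthalen-1-ol
Product: 19 4,8-dimethoxy-1-(methoxymethoxy)-3-methyl-7-(triisopropylsilyloxy)naphthalene
Conditions: NaH, THF, 0 °C; MeOCH2Cl, 0 °C → rt (under Ar)
Reagents that add atoms: chloromethyl methyl ether, COCCl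
Why: Williamson-type O-alkylation protects the oxidation-prone naphthol as a MOM acetal, which is also the directing group for the next step.

Step 10
Reactants: 19 4,8-dimethoxy-1-(methoxymethoxy)-3-methyl-7-(triisopropylsilyloxy)naphthalene
Product: 21 pinacol boronate 2-[4,8-dimethoxy-1-(methoxymethoxy)-3-methyl-7-(triisopropylsilyloxy)naphthalen-2-yl]-4,4,5,5-tetramethyl-1,3,2-dioxaborolane, via aryllithium 20 (not isolated)
Conditions: n-BuLi, TMEDA, THF, 0 °C; iPrOBpin, −78 °C → rt; H2O work-up
Reagents that add atoms: 2-isopropoxy-4,4,5,5-tetramethyl-1,3,2-dioxaborolane, CC(C)OB1OC(C)(C)C(C)(C)O1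
Why: Directed ortho-metalation by the OMOM group occurs at C2, its only ortho C–H (the bulky silyloxy group on the other ring does not direct), and the aryllithium is trapped by electrophilic borylation.

Step 11
Reactants: 21 pinacol boronate; 7 2-bromo-5-methoxy-7-methylnaphthalene-1,4-dione
Product: 22 2-[4,8-dimethoxy-1-(methoxymethoxy)-3-methyl-7-(triisopropylsilyloxy)naphthalen-2-yl]-5-methoxy-7-methylnaphthalene-1,4-dione
Conditions: Pd(OAc)2 (5 mol %), SPhos (10 mol %), K3PO4, PhMe/H2O (10:1), 70 °C
Reagents that add atoms: none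
Why: Suzuki–Miyaura cross-coupling (zerovalent palladium inserts into the quinone C–Br bond, then transmetalation and reductive elimination) fixes the biaryl bond at C2 of the quinone; the bulky biaryl phosphine tolerates the di-ortho-substituted boronate, and no stereocentre is formed.

Step 12
Reactants: 22 protected biaryl
Product: 24 burmanin C 2-(1,7-dihydroxy-4,8-dimethoxy-3-methylnaphthalen-2-yl)-5-methoxy-7-methylnaphthalene-1,4-dione, via silyl-free phenol 23 (not isolated)
Conditions: Bu4NF, AcOH, THF, 0 °C; then 3 M HCl, MeOH, 40 °C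
Reagents that add atoms: none
Why: Buffered fluoride desilylation followed by acid-catalysed acetal methanolysis frees both hydroxyls, while the three aryl methyl ethers survive because no Lewis acid is used.

**Compound list**
1 | methyl 3-methylbut-2-enoate | COC(=O)C=C(C)C | starting material
2 | lithium 1-methoxy-3-methylbuta-1,3-dien-1-olate (not isolated) | [Li]OC(OC)=CC(C)=C | intermediate
3 | 1-methoxy-3-methyl-1-(trimethylsilyloxy)buta-1,3-diene (E/Z mixture, geometry irrelevant) | COC(O[Si](C)(C)C)=CC(C)=C | intermediate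
4 | 2,5-dibromo-1,4-benzoquinone | O=C1C=C(Br)C(=O)C=C1Br | starting material
5 | 2,4a-dibromo-5-methoxy-7-methyl-5-(trimethylsilyloxy)-4a,5,8,8a-tetrahydronaphthalene-1,4-dione (racemic, cis-fused, diastereomer mixture; stereocentres lost on aromatisation; not isolated) | O=C1C=C(Br)C(=O)C2CC(C)=CC(OC)(O[Si](C)(C)C)C12Br | intermediate
6 | 2-bromo-5-hydroxy-7-methylnaphthalene-1,4-dione | Cc1cc(O)c2C(=O)C=C(Br)C(=O)c2c1 | intermediate
7 | 2-bromo-5-methoxy-7-methylnaphthalene-1,4-dione | COc1cc(C)cc2C(=O)C(Br)=CC(=O)c12 | intermediate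
8 | 3-hydroxy-2-methoxybenzoic acid | COc1c(O)cccc1C(=O)O | starting material
9 | N,N-diethyl-3-hydroxy-2-methoxybenzamide | CCN(CC)C(=O)c1cccc(O)c1OC | intermediate
10 | N,N-diethyl-2-methoxy-3-(triisopropylsilyloxy)benzamide | CCN(CC)C(=O)c1cccc(O[Si](C(C)C)(C(C)C)C(C)C)c1OC | intermediate
11 | 3-bromo-2-methylprop-1-ene (methallyl bromide) | C=C(C)CBr | starting material
12 | N,N-diethyl-6-lithio-2-methoxy-3-(triisopropylsilyloxy)benzamide (not isolated) | CCN(CC)C(=O)c1c([Li])ccc(O[Si](C(C)C)(C(C)C)C(C)C)c1OC | intermediate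
13 | [2-(diethylcarbamoyl)-3-methoxy-4-(triisopropylsilyloxy)phenyl]magnesium bromide (not isolated) | CCN(CC)C(=O)c1c([Mg]Br)ccc(O[Si](C(C)C)(C(C)C)C(C)C)c1OC | intermediate
14 | N,N-diethyl-2-methoxy-6-(2-methylprop-2-enyl)-3-(triisopropylsilyloxy)benzamide | CCN(CC)C(=O)c1c(CC(C)=C)ccc(O[Si](C(C)C)(C(C)C)C(C)C)c1OC | intermediate
15 | benzylic–allylic lithio derivative of 14 (not isolated) | CCN(CC)C(=O)c1c(C([Li])C(C)=C)ccc(O[Si](C(C)C)(C(C)C)C(C)C)c1OC | intermediate
16 | 8-methoxy-3-methyl-7-(triisopropylsilyloxy)naphthalen-1-ol | COc1c(O[Si](C(C)C)(C(C)C)C(C)C)ccc2cc(C)cc(O)c12 | intermediate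
17 | 4,4,8-trimethoxy-3-methyl-7-(triisopropylsilyloxy)naphthalen-1(4H)-one (not isolated) | COc1c(O[Si](C(C)C)(C(C)C)C(C)C)ccc2c1C(=O)C=C(C)C2(OC)OC | intermediate
18 | 4,8-dimethoxy-3-methyl-7-(triisopropylsilyloxy)naphthalen-1-ol | COc1c(O[Si](C(C)C)(C(C)C)C(C)C)ccc2c(OC)c(C)cc(O)c12 | intermediate
19 | 4,8-dimethoxy-1-(methoxymethoxy)-3-methyl-7-(triisopropylsilyloxy)naphthalene | COCOc1cc(C)c(OC)c2ccc(O[Si](C(C)C)(C(C)C)C(C)C)c(OC)c12 | intermediate
20 | 2-lithio derivative of 19 (not isolated) | COCOc1c([Li])c(C)c(OC)c2ccc(O[Si](C(C)C)(C(C)C)C(C)C)c(OC)c12 | intermediate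
21 | 2-[4,8-dimethoxy-1-(methoxymethoxy)-3-methyl-7-(triisopropylsilyloxy)naphthalen-2-yl]-4,4,5,5-tetramethyl-1,3,2-dioxaborolane | COCOc1c(B3OC(C)(C)C(C)(C)O3)c(C)c(OC)c2ccc(O[Si](C(C)C)(C(C)C)C(C)C)c(OC)c12 | intermediate
22 | 2-[4,8-dimethoxy-1-(methoxymethoxy)-3-methyl-7-(triisopropylsilyloxy)naphthalen-2-yl]-5-methoxy-7-methylnaphthalene-1,4-dione | COCOc1c(C3=CC(=O)c4c(OC)cc(C)cc4C3=O)c(C)c(OC)c2ccc(O[Si](C(C)C)(C(C)C)C(C)C)c(OC)c12 | intermediate
23 | 2-[7-hydroxy-4,8-dimethoxy-1-(methoxymethoxy)-3-methylnaphthalen-2-yl]-5-methoxy-7-methylnaphthalene-1,4-dione (not isolated) | COCOc1c(C3=CC(=O)c4c(OC)cc(C)cc4C3=O)c(C)c(OC)c2ccc(O)c(OC)c12 | intermediate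
24 | burmanin C, 2-(1,7-dihydroxy-4,8-dimethoxy-3-methylnaphthalen-2-yl)-5-methoxy-7-methylnaphthalene-1,4-dione (no stereocentre) | COc1cc(C)cc2c1C(=O)C=C(c1c(C)c(OC)c3ccc(O)c(OC)c3c1O)C2=O | target

**Step count and risks**

Total step count: 12 (steps 1–3 for the bromoquinone, steps 4–10 for the boronate, steps 11–12 for coupling and deprotection). Longest linear sequence: 9 steps (steps 4–12, from 8 to 24).

The three steps most likely to fail:

Step 11 (Suzuki coupling of a di-ortho-substituted, electron-rich boronate with a base-sensitive bromoquinone) may suffer protodeboronation or quinone decomposition in the basic aqueous medium. The fallback is a base-free Stille coupling. It sets out from 19, which is lithiated as in step 10 to 20 and quenched with Me3SnCl to give [4,8-dimethoxy-1-(methoxymethoxy)-3-methyl-7-(triisopropylsilyloxy)naphthalen-2-yl]trimethylstannane F1. Coupling of this stannane with 7 under neutral conditions (Pd(PPh3)4, CuI, DMF, 60 °C) comes back to the route at 22.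

Step 10 (OMOM-directed lithiation at the flanked C2) may compete with lateral lithiation of the neighbouring methyl group or with peri-lithiation. The fallback fixes the position by electrophilic halogenation and halogen–lithium exchange. It sets out from 18, which is brominated ortho to the free hydroxyl (NBS, CH2Cl2, −78 → 0 °C; the para position is blocked) to give 2-bromo-4,8-dimethoxy-3-methyl-7-(triisopropylsilyloxy)naphthalen-1-ol F2. Protection (NaH, MeOCH2Cl, THF) gives 2-bromo-4,8-dimethoxy-1-(methoxymethoxy)-3-methyl-7-(triisopropylsilyloxy)naphthalene F3. Bromine–lithium exchange (n-BuLi, THF, −78 °C) then gives 20 regiospecifically, and the iPrOBpin quench comes back to the route at 21.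

Step 8 (oxidative dearomatisation and one-pot reductive aromatisation) may give ortho-attack, over-oxidation or incomplete reduction. The fallback introduces the 4-methoxy group by halogenation and copper-mediated methoxylation. It sets out from 16, which is protected (NaH, MeOCH2Cl, THF) as 8-methoxy-1-(methoxymethoxy)-3-methyl-7-(triisopropylsilyloxy)naphthalene F4. Bromination para to the acetal oxygen (NBS, MeCN, 0 °C) gives 4-bromo-8-methoxy-1-(methoxymethoxy)-3-methyl-7-(triisopropylsilyloxy)naphthalene F5. Ullmann-type methoxylation (NaOMe, CuI, DMF/MeOH, 100 °C), in which the hot methoxide also removes the silyl group, gives 1,5-dimethoxy-8-(methoxymethoxy)-6-methylnaphthalen-2-ol F6. Re-silylation (iPr3SiCl, imidazole, DMF) comes back to the route at 19.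

Further compounds
F1 | step 11 | [4,8-dimethoxy-1-(methoxymethoxy)-3-methyl-7-(triisopropylsilyloxy)naphthalen-2-yl]trimethylstannane | COCOc1c([Sn](C)(C)C)c(C)c(OC)c2ccc(O[Si](C(C)C)(C(C)C)C(C)C)c(OC)c12
F2 | step 10 | 2-bromo-4,8-dimethoxy-3-methyl-7-(triisopropylsilyloxy)naphthalen-1-ol | COc1c(O[Si](C(C)C)(C(C)C)C(C)C)ccc2c(OC)c(C)c(Br)c(O)c12
F3 | step 10 | 2-bromo-4,8-dimethoxy-1-(methoxymethoxy)-3-methyl-7-(triisopropylsilyloxy)naphthalene | COCOc1c(Br)c(C)c(OC)c2ccc(O[Si](C(C)C)(C(C)C)C(C)C)c(OC)c12
F4 | step 8 | 8-methoxy-1-(methoxymethoxy)-3-methyl-7-(triisopropylsilyloxy)naphthalene | COCOc1cc(C)cc2ccc(O[Si](C(C)C)(C(C)C)C(C)C)c(OC)c12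
F5 | step 8 | 4-bromo-8-methoxy-1-(methoxymethoxy)-3-methyl-7-(triisopropylsilyloxy)naphthalene | COCOc1cc(C)c(Br)c2ccc(O[Si](C(C)C)(C(C)C)C(C)C)c(OC)c12
F6 | step 8 | 1,5-dimethoxy-8-(methoxymethoxy)-6-methylnaphthalen-2-ol | COCOc1cc(C)c(OC)c2ccc(O)c(OC)c12
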